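**Retrosynthetic overview**

1. The target is a daucane: a cyclopentane (C1 quaternary with CH3, C2, C3, C4 carbinol with isopropyl, C5) trans-fused to a cycloheptenone (C1, C5, C6 ester carbon, C7, C8 with CH3, C9, C10 ketone). The veratrate, the silyl ether and the C6–O/C5–H pair are removed last, back to a ring-fusion alkene C5=C6.
2. Key disconnection: the seven-membered ring is opened at C8–C9 and C10–C1 to a cis-1-methyl-2-cyclopentenylcyclopropyl diazomethyl ketone. A tandem Wolff/Cope rearrangement makes both bonds and sacrifices the cyclopropane bond C6–C8, which is not in the target.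
3. Enabling feature: the ring segment O=C10–C9H=C8(CH3)–C7H2–C6–C5 on quaternary C1 is a cyclohepta-2,5-dienone retron once C5=C6 is an alkene. C9–C10 is then a ketene, C6–C7–C8 a cyclopropane, and C5=C1 the alkene of a 2-methylcyclopentene.
4. The cyclopentene comes from (S)-terpinen-4-ol by ozonolytic C–C cleavage and aldol reclosure (six- to five-membered ring, carbinol centre kept). The cyclopropane comes from a (Z)-allylic alcohol by Charette cyclopropanation, and its configuration is relayed to C1.
5. Ring order: cyclohexene (chiral pool, cleaved) → cyclopentene → cyclopropane (temporary) → cycloheptadienone (key step).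

Key step: step 9

Assumption: commercial (S)-(+)-terpinen-4-ol is used enantiomerically pure; any minor enantiomer would appear after step 6 as a separable diastereomer of 9.
Abbreviation: R* = (5R)-2-methyl-5-(propan-2-yl)-5-[(triethylsilyl)oxy]cyclopent-1-en-1-yl.

**Route**

Step 1
Reactants: 1 (S)-(+)-terpinen-4-ol, (1S)-4-methyl-1-(propan-2-yl)cyclohex-3-en-1-ol
Product: 2 triethyl{[(1S)-4-methyl-1-(propan-2-yl)cyclohex-3-en-1-yl]oxy}silane
Conditions: Et3SiOTf, 2,6-lutidine, CH2Cl2, 0 °C to rt
Reagents that add atoms: triethylsilyl trifluoromethanesulfonate, CC[Si](CC)(CC)OS(=O)(=O)C(F)(F)F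
Why: Silyl triflate silylation of a hindered tertiary alcohol; the ether masks the carbinol (which would otherwise add to the ketene and direct later oxidations) until the last step.

Step 2
Reactants: 2 triethylsilyl ether of terpinen-4-ol
Product: 4 (3S)-6-oxo-3-(propan-2-yl)-3-[(triethylsilyl)oxy]heptanal, via ozonide 3 (not isolated)
Conditions: O3, CH2Cl2, −78 °C; then PPh3, −78 °C to rt
Reagents that add atoms: ozone, [O-][O+]=O
Why: Ozonolysis with reductive work-up cleaves the only C=C bond of the chiral-pool ring to the 1,6-keto aldehyde and leaves the carbinol stereocentre untouched.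

Step 3
Reactants: 4 keto aldehyde
Product: 5 (5R)-2-methyl-5-(propan-2-yl)-5-[(triethylsilyl)oxy]cyclopent-1-ene-1-carbaldehyde
Conditions: Bn2NH·CF3CO2H (0.3 equiv), toluene, rt to 50 °C
Reagents that add atoms: none
Why: Amine-salt-catalysed intramolecular aldol condensation, in which the aldehyde-derived enamine adds 5-exo to the methyl ketone and dehydration gives the tetrasubstituted enal, the regiochemistry being that known for terpene-derived 1,6-keto aldehydes.

Step 4
Reactants: 5 cyclopentene carbaldehyde; 6 ethyl 2-[bis(2,2,2-trifluoroethoxy)phosphoryl]propanoate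
Product: 7 ethyl (2Z)-2-methyl-3-R*-prop-2-enoate
Conditions: KN(SiMe3)2, 18-crown-6, THF, −78 to −40 °C
Reagents that add atoms: ethyl 2-[bis(2,2,2-trifluoroethoxy)phosphoryl]propanoate, CCOC(=O)C(C)P(=O)(OCC(F)(F)F)OCC(F)(F)F
Why: Still–Gennari olefination, whose fast, irreversible elimination from the kinetic adduct should give the (Z)-trisubstituted enoate and so place the ester cis to the cyclopentenyl group, as the cis-cyclopropane later requires.

Step 5
Reactants: 7 (Z)-dienoate
Product: 8 (2Z)-2-methyl-3-R*-prop-2-en-1-ol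
Conditions: iBu2AlH (2.5 equiv), CH2Cl2, −78 °C; aq potassium sodium tartrate
Reagents that add atoms: none
Why: 1,2-Reduction of the conjugated ester by the aluminium hydride gives the allylic alcohol with the alkene geometry retained.

Step 6
Reactants: 8 (Z)-allylic alcohol
Product: 9 [(1S,2R)-1-methyl-2-R*-cyclopropyl]methanol (hydroxymethyl and R* cis)
Conditions: Zn(CH2I)2·DME (from Et2Zn, CH2I2, DME), (4R,5R)-2-butyl-N,N,N′,N′-tetramethyl-1,3,2-dioxaborolane-4,5-dicarboxamide (1.2 equiv), CH2Cl2, −10 °C to rt; aq NH4Cl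
Reagents that add atoms: diiodomethane, ICI
Why: Charette asymmetric Simmons–Smith cyclopropanation: methylene is delivered only to the alkene allylic to the zinc alkoxide, the Z geometry is translated stereospecifically into the cis relationship, and the (4R,5R)-dioxaborolane selects the alkene face that gives the (1S,2R) ring, by the established facial model for this ligand.

Step 7
Reactants: 9 cyclopropylmethanol
Product: 11 (1S,2S)-1-methyl-2-R*-cyclopropane-1-carboxylic acid, via aldehyde 10 (not isolated)
Conditions: TEMPO (0.2 equiv), PhI(OAc)2 (2.2 equiv), MeCN/H2O (1:1), rt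
Reagents that add atoms: water, O
Why: Oxoammonium-mediated oxidation of the primary alcohol through the aldehyde hydrate to the acid under near-neutral conditions that the silyl ether, cyclopropane and tetrasubstituted alkene should tolerate.

Step 8
Reactants: 11 cyclopropanecarboxylic acid
Product: 13 2-diazo-1-[(1S,2S)-1-methyl-2-R*-cyclopropyl]ethan-1-one, via acid chloride 12 (not isolated)
Conditions: 1-chloro-N,N,2-trimethylprop-1-en-1-amine, CH2Cl2, 0 °C to rt; then CH2N2 (3 equiv), Et2O, 0 °C
Reagents that add atoms: diazomethane, C=[N+]=[N-]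
Why: Neutral acid chloride formation (no HCl, so no silyl loss or acid-induced lactonisation onto the alkene) followed by acylation of diazomethane, the first stage of an Arndt–Eistert sequence; the α-quaternary acid chloride cannot form a ketene and no stereocentre is touched.

Step 9
Reactants: 13 diazoketone
Product: 15 (3R,8aS)-6,8a-dimethyl-3-(propan-2-yl)-3-[(triethylsilyl)oxy]-2,3,5,8a-tetrahydroazulen-8(1H)-one, via ketene 14 (not isolated)
Conditions: AgO2CPh (0.1 equiv), Et3N (1 equiv), THF (0.01 M), sonication, 45 °C, dark; then 65 °C until the ketene is consumed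
Reagents that add atoms: none
Why: AgO2CPh/Et3N decomposes the diazoketone and the cyclopropyl carbon C8 migrates with retention to the former diazo carbon (Wolff rearrangement, bond C8–C9), giving ketene 14, in which the C9=C10 bond and the cis 2-methylcyclopentenyl alkene C5=C1 flank the strained C6–C8 bond as a 1,5-diene; a [3,3] shift through the endo boat then forms C10–C1 and cleaves C6–C8, driven by release of cyclopropane strain and conversion of the ketene into a ketone. The closest known reaction type is the tandem Wolff/Cope rearrangement of cis-2-alkenylcyclopropyl diazomethyl ketones to ring-fused cyclohepta-2,5-dienones. The seven-membered ring closes by concerted 3,3-sigmatropic bond formation between the ketene carbonyl carbon and the alkene terminus, the three-membered ring being expanded by four atoms. The new quaternary centre C1 is controlled by the cyclopropane configuration from step 6: in the boat array the (1S,2R)-cyclopropane can present only the cyclopentene face anti to the silyloxy group to the ketene, so chirality passes from C6/C8 (which become sp2) to C1. The step needs the cis relationship of acyl and alkenyl groups (secured by the Z-alkene and the stereospecific cyclopropanation), a Cope shift that outruns ketene capture (dilute aprotic medium, no free hydroxyl group, warming because the alkene terminus carries an inward methyl group), and exclusion of ultraviolet light so that the β,γ-unsaturated ketone does not undergo a 1,3-acyl shift.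

Step 10
Reactants: 15 cyclohepta-2,5-dienone
Product: 16 (3R,3aR,8aS)-6,8a-dimethyl-3-(propan-2-yl)-3-[(triethylsilyl)oxy]-2,3,3a,8a-tetrahydroazulen-8(1H)-one (H-3a anti to the 8a-methyl group, trans ring fusion)
Conditions: DBU (0.2 equiv), toluene, rt, argon
Reagents that add atoms: none
Why: Base-mediated conjugation: deprotonation at the doubly allylic C7 and reprotonation of the extended enolate at C5 moves the ring-fusion alkene into the 2,4-dienone, and C5–H is set under thermodynamic control, the trans-fused isomer being expected because the cycloheptadienone needs a large torsion at its only sp3–sp3 bond and C6 then avoids the isopropyl group.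

Step 11
Reactants: 16 conjugated 2,4-dienone
Product: 17 4,5-epoxide of 16 (azulene locants, i.e. at C6=C7; oxygen on the face of H-3a, anti to the five-membered ring)
Conditions: mCPBA, NaHCO3, CH2Cl2, 0 °C
Reagents that add atoms: 3-chloroperoxybenzoic acid, OOC(=O)c1cccc(Cl)c1
Why: Prilezhaev epoxidation is selective for the distal, more electron-rich γ,δ-alkene of a dienone and should occur from the face of H-5, away from the quaternary C4, which sets the C6–O configuration.

Step 12
Reactants: 17 γ,δ-epoxy enone
Product: 19 (3R,3aS,4S,8aS)-4-hydroxy-6,8a-dimethyl-3-(propan-2-yl)-3-[(triethylsilyl)oxy]-2,3,3a,4,5,8a-hexahydroazulen-8(1H)-one, via deconjugated enone 18 (not isolated)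
Conditions: SmI2 (2.2 equiv), THF/MeOH, −78 °C; then DBU (0.1 equiv), CH2Cl2, rt
Reagents that add atoms: none
Why: Single-electron reduction of the vinylogous epoxy ketone cleaves the γ C–O bond, kinetic α-protonation gives the β,γ-enone 18, and mild base returns the alkene to conjugation, the C6 carbinol configuration being untouched.

Step 13
Reactants: 19 δ-hydroxy enone; 20 3,4-dimethoxybenzoyl chloride
Product: 21 (3R,3aS,4S,8aS)-6,8a-dimethyl-8-oxo-3-(propan-2-yl)-3-[(triethylsilyl)oxy]-1,2,3,3a,4,5,8,8a-octahydroazulen-4-yl 3,4-dimethoxybenzoate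
Conditions: 20 (1.5 equiv), DMAP (0.2 equiv), pyridine, CH2Cl2, 0 °C to rt
Reagents that add atoms: 3,4-dimethoxybenzoyl chloride, COc1ccc(C(Cl)=O)cc1OC
Why: DMAP-catalysed acylation of the only free (secondary) hydroxyl group under weakly basic conditions that should not trigger vinylogous elimination.

Step 14
Reactants: 21 silyl-protected ester
Product: 22 (3R,3aS,4S,8aS)-3-hydroxy-6,8a-dimethyl-8-oxo-3-(propan-2-yl)-1,2,3,3a,4,5,8,8a-octahydroazulen-4-yl 3,4-dimethoxybenzoate (target)
Conditions: HF·pyridine, pyridine, THF, 0 °C to rt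
Reagents that add atoms: none
Why: Fluoride-mediated cleavage of the tertiary silyl ether in a buffered, non-basic medium, which avoids acyl migration to the tertiary alcohol and vinylogous β-elimination of the veratrate.

**Compound list**

1 | (S)-(+)-terpinen-4-ol | CC1=CC[C@](O)(C(C)C)CC1 | starting material
2 | triethyl{[(1S)-4-methyl-1-(propan-2-yl)cyclohex-3-en-1-yl]oxy}silane | CC1=CC[C@](O[Si](CC)(CC)CC)(C(C)C)CC1 | intermediate
3 | ozonide (1,2,4-trioxolane) of 2, mixture at the two acetal carbons | CC12CC[C@@](O[Si](CC)(CC)CC)(C(C)C)CC(OO1)O2 | intermediate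
4 | (3S)-6-oxo-3-(propan-2-yl)-3-[(triethylsilyl)oxy]heptanal | O=CC[C@](O[Si](CC)(CC)CC)(C(C)C)CCC(C)=O | intermediate
5 | (5R)-2-methyl-5-(propan-2-yl)-5-[(triethylsilyl)oxy]cyclopent-1-ene-1-carbaldehyde | O=CC1=C(C)CC[C@@]1(O[Si](CC)(CC)CC)C(C)C | intermediate
6 | ethyl 2-[bis(2,2,2-trifluoroethoxy)phosphoryl]propanoate | CCOC(=O)C(C)P(=O)(OCC(F)(F)F)OCC(F)(F)F | starting material
7 | ethyl (2Z)-2-methyl-3-R*-prop-2-enoate | CCOC(=O)/C(C)=C\C1=C(C)CC[C@@]1(O[Si](CC)(CC)CC)C(C)C | intermediate
8 | (2Z)-2-methyl-3-R*-prop-2-en-1-ol | OC/C(C)=C\C1=C(C)CC[C@@]1(O[Si](CC)(CC)CC)C(C)C | intermediate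
9 | [(1S,2R)-1-methyl-2-R*-cyclopropyl]methanol | OC[C@@]1(C)C[C@H]1C2=C(C)CC[C@@]2(O[Si](CC)(CC)CC)C(C)C | intermediate
10 | (1S,2S)-1-methyl-2-R*-cyclopropane-1-carbaldehyde | O=C[C@@]1(C)C[C@H]1C2=C(C)CC[C@@]2(O[Si](CC)(CC)CC)C(C)C | intermediate
11 | (1S,2S)-1-methyl-2-R*-cyclopropane-1-carboxylic acid | OC(=O)[C@@]1(C)C[C@H]1C2=C(C)CC[C@@]2(O[Si](CC)(CC)CC)C(C)C | intermediate
12 | (1S,2S)-1-methyl-2-R*-cyclopropane-1-carbonyl chloride | ClC(=O)[C@@]1(C)C[C@H]1C2=C(C)CC[C@@]2(O[Si](CC)(CC)CC)C(C)C | intermediate
13 | 2-diazo-1-[(1S,2S)-1-methyl-2-R*-cyclopropyl]ethan-1-one | [N-]=[N+]=CC(=O)[C@@]1(C)C[C@H]1C2=C(C)CC[C@@]2(O[Si](CC)(CC)CC)C(C)C | intermediate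
14 | 2-[(1S,2R)-1-methyl-2-R*-cyclopropyl]ethen-1-one (ketene) | O=C=C[C@@]1(C)C[C@H]1C2=C(C)CC[C@@]2(O[Si](CC)(CC)CC)C(C)C | intermediate
15 | (3R,8aS)-6,8a-dimethyl-3-(propan-2-yl)-3-[(triethylsilyl)oxy]-2,3,5,8a-tetrahydroazulen-8(1H)-one | CC1=CC(=O)[C@@]2(C)CC[C@@](O[Si](CC)(CC)CC)(C(C)C)C2=CC1 | intermediate
16 | (3R,3aR,8aS)-6,8a-dimethyl-3-(propan-2-yl)-3-[(triethylsilyl)oxy]-2,3,3a,8a-tetrahydroazulen-8(1H)-one | CC1=CC(=O)[C@@]2(C)CC[C@@](O[Si](CC)(CC)CC)(C(C)C)[C@@H]2C=C1 | intermediate
17 | 4,5-epoxide of 16, oxygen cis to H-3a | CC1=CC(=O)[C@@]2(C)CC[C@@](O[Si](CC)(CC)CC)(C(C)C)[C@@H]2[C@H]3O[C@@H]13 | intermediate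
18 | (3R,3aS,4S,8aS)-4-hydroxy-6,8a-dimethyl-3-(propan-2-yl)-3-[(triethylsilyl)oxy]-2,3,3a,4,7,8a-hexahydroazulen-8(1H)-one | O[C@H]1C=C(C)CC(=O)[C@@]2(C)CC[C@@](O[Si](CC)(CC)CC)(C(C)C)[C@H]12 | intermediate
19 | (3R,3aS,4S,8aS)-4-hydroxy-6,8a-dimethyl-3-(propan-2-yl)-3-[(triethylsilyl)oxy]-2,3,3a,4,5,8a-hexahydroazulen-8(1H)-one | O[C@H]1CC(C)=CC(=O)[C@@]2(C)CC[C@@](O[Si](CC)(CC)CC)(C(C)C)[C@H]12 | intermediate
20 | 3,4-dimethoxybenzoyl chloride | COc1ccc(C(Cl)=O)cc1OC | starting material
21 | (3R,3aS,4S,8aS)-6,8a-dimethyl-8-oxo-3-(propan-2-yl)-3-[(triethylsilyl)oxy]-1,2,3,3a,4,5,8,8a-octahydroazulen-4-yl 3,4-dimethoxybenzoate | COc1ccc(C(=O)O[C@H]2CC(C)=CC(=O)[C@@]3(C)CC[C@@](O[Si](CC)(CC)CC)(C(C)C)[C@H]23)cc1OC | intermediate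
22 | (3R,3aS,4S,8aS)-3-hydroxy-6,8a-dimethyl-8-oxo-3-(propan-2-yl)-1,2,3,3a,4,5,8,8a-octahydroazulen-4-yl 3,4-dimethoxybenzoate | COc1ccc(C(=O)O[C@H]2CC(C)=CC(=O)[C@@]3(C)CC[C@@](O)(C(C)C)[C@H]23)cc1OC | target

**Step count and risks**

Total step count: 14. Longest linear sequence: 14 steps (1 to 22).

Steps most likely to fail:

Step 9. The [3,3] shift may be retarded by the inward methyl group on the fully substituted alkene terminus, so that the monoalkylketene is lost to dimerisation or to adventitious nucleophiles before it rearranges. Fallback (sets out from 13, returns at 15): the two bonds are made in separate operations. Wolff rearrangement of 13 in methanol (AgO2CPh, Et3N, MeOH) should give the homologated methyl ester F1. iBu2AlH at −78 °C should give the aldehyde F2, and Me3SiOTf/Et3N the trimethylsilyl enol ether F3. F3 is a stable siloxy-divinylcyclopropane that can be heated (toluene, 110–140 °C, sealed tube) for as long as the Cope rearrangement needs, giving the allylic silyl ether F4. K2CO3/MeOH should free the allylic alcohol F5, and MnO2 should oxidise it to 15.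

Step 10. C5 is set by reversible protonation of an extended enolate, so an unfavourable ratio of ring-fusion epimers, incomplete conjugation, or loss of the tertiary silyloxy group by vinylogous β-elimination from the same enolate are possible. Fallback (sets out from 15, returns at 21): a base-free syn hydration under kinetic control. Conjugate reduction of the enone of 15 with [(Ph3P)CuH]6 should give the saturated ketone F6 (mixture at the methyl-bearing carbon). BH3·THF then reduces the ketone and hydroborates the only remaining alkene from the face anti to the angular methyl and silyloxy groups; NaBO3 oxidation should give the diol F7, in which H-5 and the C6 oxygen are cis by syn addition. The less hindered C6 hydroxyl is acylated with 20 (DMAP, pyridine) to the monoester F8, and Dess–Martin oxidation of the remaining neopentyl alcohol gives the ketone F9. IBX dehydrogenation (DMSO/toluene, 70 °C) can only go toward C9 because C1 is quaternary; it restores the enone and gives 21.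

Step 6. Facial selectivity may be poor if the reagent control of the dioxaborolane is overridden by the bias of the bulky, chiral cyclopentenyl group cis to the hydroxymethyl group, and methylene transfer to this hindered alkene may be sluggish. Fallback (sets out from 8, returns at 9): ligand-free Furukawa-modified Simmons–Smith cyclopropanation (Et2Zn, CH2I2, CH2Cl2, 0 °C), directed only by the zinc alkoxide, is stereospecific for the cis ring but not face-selective. Because the carbinol centre is fixed, the two products are diastereomers, 9 and its cyclopropane epimer F10, and should be separable by chromatography; 9 re-enters the route at step 7.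

Further compounds
F1 | step 9 | methyl 2-(cis-1-methyl-2-R*-cyclopropyl)acetate, ring configuration as in 14 | COC(=O)C[C@@]1(C)C[C@H]1C2=C(C)CC[C@@]2(O[Si](CC)(CC)CC)C(C)C
F2 | step 9 | 2-(cis-1-methyl-2-R*-cyclopropyl)acetaldehyde | O=CC[C@@]1(C)C[C@H]1C2=C(C)CC[C@@]2(O[Si](CC)(CC)CC)C(C)C
F3 | step 9 | trimethylsilyl enol ether of F2, E/Z mixture | C[Si](C)(C)OC=C[C@@]1(C)C[C@H]1C2=C(C)CC[C@@]2(O[Si](CC)(CC)CC)C(C)C
F4 | step 9 | 8-trimethylsilyl ether of the allylic alcohol corresponding to 15, mixture at C-8 | CC1=CC(O[Si](C)(C)C)[C@@]2(C)CC[C@@](O[Si](CC)(CC)CC)(C(C)C)C2=CC1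
F5 | step 9 | allylic alcohol corresponding to 15 (8-hydroxy in place of 8-oxo), mixture at C-8 | CC1=CC(O)[C@@]2(C)CC[C@@](O[Si](CC)(CC)CC)(C(C)C)C2=CC1
F6 | step 10 | 6,7-dihydro derivative of 15 (saturated ketone, ring-fusion alkene kept), mixture at C-6 | CC1CC(=O)[C@@]2(C)CC[C@@](O[Si](CC)(CC)CC)(C(C)C)C2=CC1
F7 | step 10 | 4,8-diol from hydroboration of F6 (3aS,4S,8aS; mixtures at C-6 and C-8) | O[C@H]1CC(C)CC(O)[C@@]2(C)CC[C@@](O[Si](CC)(CC)CC)(C(C)C)[C@H]12
F8 | step 10 | 4-(3,4-dimethoxybenzoate) of F7 | COc1ccc(C(=O)O[C@H]2CC(C)CC(O)[C@@]3(C)CC[C@@](O[Si](CC)(CC)CC)(C(C)C)[C@H]23)cc1OC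
F9 | step 10 | 6,7-dihydro derivative of 21 (saturated 8-ketone), mixture at C-6 | COc1ccc(C(=O)O[C@H]2CC(C)CC(=O)[C@@]3(C)CC[C@@](O[Si](CC)(CC)CC)(C(C)C)[C@H]23)cc1OC
F10 | step 6 | [(1R,2S)-1-methyl-2-R*-cyclopropyl]methanol, cyclopropane epimer of 9 | OC[C@]1(C)C[C@@H]1C2=C(C)CC[C@@]2(O[Si](CC)(CC)CC)C(C)C
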